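The earlier runs and the new flask were computed with constants of no real substance.

At late times the readings stopped moving, so I reckoned with the ratio of the two amounts and not with their progress.

| flask | substrate | first nucleophile | second nucleophile | remark | time |
|---|---|---|---|---|---|
| grey | 0.25 mM | 0.75 mM | 0.475 mM | run made earlier |  |
| teal | 1 mM | 0.75 mM | 0.475 mM | run made earlier |  |
| ochre | 0.50 mM | 0.75 mM | 0.24 mM | run made earlier |  |
| flask | 0.50 mM | 0.750 mM | 0.475 mM |  | 4.0 min |

| run | time / min | other capture product / % | target / % |
|---|---|---|---|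
| grey | 1.33 | 19.6 | 29.4 |
| grey | 2.50 | 17.9 | 29.7 |
| grey | 4.00 | 18.6 | 30.1 |
| grey | 5.00 | 18.6 | 31.3 |
| teal | 1.33 | 16.9 | 26.8 |
| teal | 2.50 | 15.4 | 28.5 |
| teal | 4.00 | 15.2 | 27.3 |
| teal | 5.00 | 17.0 | 26.1 |
| ochre | 0.417 | 9.2 | 30.8 |
| ochre | 0.833 | 10.6 | 30.9 |
| ochre | 2.00 | 8.6 | 30.0 |
| ochre | 5.00 | 9.8 | 31.8 |

(standard deviation of a reading: 1 percentage point)

- ratio of other capture product to target at 1.5 s
- ratio of other capture product to target at 15 s
- ratio of other capture product to target at 4.0 min



I compared the two amounts as read. The ochre run read a mean ratio of other capture product to target of 0.309. I divided it by that run's second nucleophile: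

ratio per mM = 0.309 / 0.24 mM = 1.29 mM⁻¹

This is the product ratio per mM of second nucleophile, an apparent selectivity factor read from amounts at 0.75 mM of first nucleophile. It gave me the ratio of amounts I expected in the flask:

expected in the flask: 1.29 mM⁻¹ × 0.475 mM = 0.612

The grey and teal runs, which played no part in this, read 0.620 and 0.593.

Then I asked how the comparison drifts. Each capture slows as it spends its own nucleophile. I took the ochre target reading at its last time and counted that spending alone:

target rate slowed by a factor 0.788

other capture slowed by a factor 0.795

drift of the comparison: 1.01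

So I committed to about 0.612 at each asked time.

The forecast gave 0.61 (0.45 to 0.75), 0.61 (0.53 to 0.68) and 0.6 (0.55 to 0.66). Its ground: “The ratio of parallel captures should hold at early times too”.

The flask gave 0.638 at 1.5 s, 0.623 at 15 s and 0.616 at 4.0 min.

    substrate → intermediate (k = 0.100 s⁻¹)
    first nucleophile + intermediate → target (k = 460 M⁻¹ s⁻¹)
    second nucleophile + intermediate → other capture product (k = 470 M⁻¹ s⁻¹)
    intermediate → solvolysis product (k = 0.340 s⁻¹)
    second nucleophile ⇌ dormant form (K = 8.90, k = 0.0350 s⁻¹)
    target ⇌ isomer of the product (K = 0.330, k = 0.0360 s⁻¹)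

The flask held something the ratio does not show: at 0.400 min its second nucleophile stood at 35.0 % of charge, lower than my reckoned factor, beside 0.224 mM of dormant form. The flask's own ratio at 4.0 min gives 1.30 mM⁻¹ per its second nucleophile charge, against my 1.29 mM⁻¹.

In the neighbour flask with 1.9 mM of second nucleophile, the product ratio per mM gives 2.45. The computed ratio there was 2.50 at 15 s and 2.43 at 4.0 min.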